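**Plan**

1. Ret­ro­syn­the­sis: the two aryl O–CH3 bonds are cut last. Ring A (the ring with one OH) is taken back to a cyclohex-2-enone, and the macrocycle is opened at the bond between the ring B oxygen and C-3 of ring A. This gives a phenol tethered to a 3-chlorocyclohex-2-enone.
2. Enabling feature: ring A carries OH, O-aryl and the chain on C-1, C-3 and C-5, the pattern of a 5-alkylcyclohexane-1,3-dione, so C-3 can be the β-carbon of a chloroenone. The bridging oxygen sits on C-1 of ring B between the C-2 oxygen and the C-6 chain, hindered for metal-catalysed arylation but a good nucleophile for addition–elimination.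
3. Further cuts: the dione goes back to a methyl enone plus diethyl malonate, the enone to a chain aldehyde, and the aryl–CH2 bond to an aryl Grignard reagent and a C15 bromo ester from pentadecanolide.
4. Forward order: chain joined to ring B (steps 1–3), phenol oxygen placed on ring B (steps 4–5), six-membered carbocycle built at the far chain end (steps 6–9), 20-membered ring closed at O–C-3 (step 10), ring A aromatised (step 11), methyl ethers removed (step 12).
5. Stereochemistry: the target has no stereocentre. The single sp3 centre (C-5) of the chloroenone and of the macrocyclic enone is carried racemic and disappears on aromatisation.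

Key step: step 10

**Route**

Step 1
Reactants: 1 omega-pentadecalactone (oxacyclohexadecan-2-one)
Product: 2 methyl 15-hydroxypentadecanoate
Conditions: MeOH, H2SO4 (catalytic), reflux
Reagents that add atoms: methanol, CO
Why: Acid-catalysed transesterification in a large excess of methanol opens the 16-membered lactone to the hydroxy methyl ester, because re-closure of the large ring is entropically disfavoured.

Step 2
Reactants: 2 methyl 15-hydroxypentadecanoate
Product: 3 methyl 15-bromopentadecanoate
Conditions: CBr4, PPh3, CH2Cl2, 0 °C to rt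
Reagents that add atoms: carbon tetrabromide, BrC(Br)(Br)Br
Why: Appel reaction, in which the primary alcohol is activated as an alkoxyphosphonium ion and displaced by bromide under neutral conditions that leave the methyl ester alone.

Step 3
Reactants: 3 methyl 15-bromopentadecanoate; 4 1-bromo-3,5-dimethoxybenzene
Product: 6 methyl 15-(3,5-dimethoxyphenyl)pentadecanoate, via (3,5-dimethoxyphenyl)magnesium bromide 5 (not isolated)
Conditions: 4, Mg turnings, THF, reflux; then added slowly to 3, FeCl3 (5 mol %), TMEDA, THF, 0 °C
Reagents that add atoms: none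
Why: Iron-catalysed Kumada-type cross-coupling of an aryl Grignard reagent with a primary alkyl bromide (FeCl3/TMEDA, slow Grignard addition) should form the aryl–CH2 bond faster than the Grignard reagent adds to the distant methyl ester, a group this coupling is known to tolerate.

Step 4
Reactants: 6 methyl 15-(3,5-dimethoxyphenyl)pentadecanoate
Product: 8 methyl 15-(2-formyl-3,5-dimethoxyphenyl)pentadecanoate, via aryl iminium chloride 7 (not isolated)
Conditions: POCl3, DMF, 0 to 70 °C; then ice-water
Reagents that add atoms: N,N-dimethylformamide, CN(C)C=O; water, O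
Why: Vilsmeier–Haack formylation of a 5-alkylresorcinol dimethyl ether is expected at C-2 (para to one methoxy group, ortho to the other, beside the chain) and not at the more crowded C-4 between the two methoxy groups, as with orcinol and olivetol dimethyl ethers, and the iminium salt is hydrolysed to the aldehyde on quenching.

Step 5
Reactants: 8 methyl 15-(2-formyl-3,5-dimethoxyphenyl)pentadecanoate
Product: 10 methyl 15-(2-hydroxy-3,5-dimethoxyphenyl)pentadecanoate, via aryl formate 9 (not isolated)
Conditions: mCPBA (1.05 equiv), CH2Cl2, 0 °C to rt; then K2CO3 (catalytic), MeOH, rt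
Reagents that add atoms: 3-chloroperbenzoic acid, OOC(=O)c1cccc(Cl)c1
Why: Baeyer–Villiger oxidation in its Dakin variant, in which the electron-rich aryl group of the ortho,para-dimethoxybenzaldehyde migrates in the Criegee adduct in preference to hydride and the aryl formate is then cleaved by carbonate-catalysed methanolysis that cannot change a methyl ester.

Step 6
Reactants: 10 methyl 15-(2-hydroxy-3,5-dimethoxyphenyl)pentadecanoate
Product: 11 15-(2-hydroxy-3,5-dimethoxyphenyl)pentadecanal
Conditions: iBu2AlH (2.2 equiv), CH2Cl2, −78 °C; then MeOH, aq. KNaC4H4O6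
Reagents that add atoms: none
Why: Partial reduction of a methyl ester with iBu2AlH at −78 °C stops at the aluminium hemiacetal, which collapses to the aldehyde only on work-up, the first equivalent of hydride being consumed by the phenol.

Step 7
Reactants: 11 15-(2-hydroxy-3,5-dimethoxyphenyl)pentadecanal; 12 1-(triphenylphosphoranylidene)propan-2-one
Product: 13 (E)-18-(2-hydroxy-3,5-dimethoxyphenyl)octadec-3-en-2-one
Conditions: toluene, 90 °C
Reagents that add atoms: none
Why: Wittig olefination with the stabilised acetonylidene ylide should give the (E)-enone, and the ylide is too weak a base to be quenched by the phenol or to enolise the aldehyde.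

Step 8
Reactants: 13 (E)-18-(2-hydroxy-3,5-dimethoxyphenyl)octadec-3-en-2-one; 14 diethyl malonate
Product: 18 5-[14-(2-hydroxy-3,5-dimethoxyphenyl)tetradecyl]cyclohexane-1,3-dione, via Michael adduct 15 (not isolated), via cyclic keto ester 16 (not isolated), via keto acid 17 (not isolated)
Conditions: NaOEt (2.2 equiv), EtOH, reflux, Ar; then aq. NaOH, reflux; then aq. HCl, reflux
Reagents that add atoms: none
Why: Classical dimedone-type annulation (Michael addition of the sodium enolate of diethyl malonate to the enone, Claisen closure of the methyl ketone enolate onto one ester, saponification and decarboxylation of the β-keto acid), giving an achiral 5-substituted cyclohexane-1,3-dione while the phenol is only a spectator sodium phenoxide kept under argon.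

Step 9
Reactants: 18 5-[14-(2-hydroxy-3,5-dimethoxyphenyl)tetradecyl]cyclohexane-1,3-dione
Product: 19 3-chloro-5-[14-(2-hydroxy-3,5-dimethoxyphenyl)tetradecyl]cyclohex-2-en-1-one (racemic)
Conditions: (COCl)2 (1.1 equiv), DMF (catalytic), CH2Cl2, 0 °C to rt
Reagents that add atoms: oxalyl chloride, ClC(=O)C(Cl)=O
Why: Vinylogous acid chloride formation from a cyclic 1,3-dione with oxalyl chloride and catalytic DMF, in which the enol (a vinylogous carboxylic acid) should react with the chloroiminium species far faster than the hindered phenol in the absence of base, either enantiotopic carbonyl reacts so that C-5 arises racemic, and any aryl oxalate formed is cleaved on NaHCO3 work-up.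

Step 10
Reactants: 19 3-chloro-5-[14-(2-hydroxy-3,5-dimethoxyphenyl)tetradecyl]cyclohex-2-en-1-one (racemic)
Product: 20 macrocyclic enone in which the phenol oxygen of 19 replaces Cl at C-3 of the cyclohexenone (20-membered ring; racemic)
Conditions: Cs2CO3 (3 equiv), degassed DMF, 60 °C, Ar, syringe-pump addition of 19 over 12 h (final 2 mM)
Reagents that add atoms: none
Why: Cs2CO3 deprotonates the ring B phenol, the caesium phenoxide adds through oxygen to C-3 (the β-carbon) of the tethered 3-chlorocyclohex-2-enone, and the enolate so formed expels chloride to restore the enone (addition–elimination, a vinylogous acyl substitution). The closest known reactions are the intermolecular etherification of phenols with 3-chlorocyclohex-2-enones under carbonate bases and macrocyclic diaryl ether closures by SNAr, which follow the same addition–elimination logic. The 20-membered ring closes by exo attack on a trigonal carbon (the attacked C=C lies outside the new ring), and the saturated (CH2)14 tether puts no strain on that trajectory. No stereocentre is created, and C-5 stays racemic until it is erased in step 11. The step needs ring closure to beat intermolecular etherification, which slow addition into dilute warm Cs2CO3/DMF should secure by keeping the phenoxide concentration low, and it needs O-attack to beat C-attack, which the substrate secures because both ortho positions and the para position of the phenoxide are substituted and the electrophile offers one unhindered sp2 carbon bearing the leaving group.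

Step 11
Reactants: 20 macrocyclic enone (racemic)
Product: 21 macrocyclic 3-aryloxy-5-alkylphenol (ring A aromatic; di-O-methyl ether of the target)
Conditions: Pd(O2CCF3)2 (5 mol %), 2-(dimethylamino)pyridine (10 mol %), TsOH (20 mol %), 4 Å molecular sieves, O2 (1 atm), DMSO, 80 °C
Reagents that add atoms: none
Why: Aerobic dehydrogenation of a cyclohexenone to a phenol catalysed by divalent palladium, in which a palladium enolate at C-6 undergoes β-hydride elimination of the C-5 hydrogen, the 3-aryloxycyclohexa-2,5-dienone tautomerises to the phenol and O2 reoxidises zerovalent palladium, which also removes the only stereocentre.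

Step 12
Reactants: 21 macrocyclic 3-aryloxy-5-alkylphenol
Product: 22 CNP0173380.0 (target; both ring B oxygens free)
Conditions: BBr3 (6 equiv), CH2Cl2, −78 °C to rt; then H2O
Reagents that add atoms: none
Why: BBr3 cleavage of aryl methyl ethers (Lewis acid–base complex, then bromide attack at methyl) should free both ring B hydroxyls while the diaryl ether, whose sp2 carbons cannot be displaced, and the saturated chain remain.

**Compound list**

1 | omega-pentadecalactone (oxacyclohexadecan-2-one) | O=C1CCCCCCCCCCCCCCO1 | starting material
2 | methyl 15-hydroxypentadecanoate | COC(=O)CCCCCCCCCCCCCCO | intermediate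
3 | methyl 15-bromopentadecanoate | COC(=O)CCCCCCCCCCCCCCBr | intermediate
4 | 1-bromo-3,5-dimethoxybenzene | COc1cc(Br)cc(OC)c1 | starting material
5 | (3,5-dimethoxyphenyl)magnesium bromide (formed in the flask, not isolated) | COc1cc([Mg]Br)cc(OC)c1 | intermediate
6 | methyl 15-(3,5-dimethoxyphenyl)pentadecanoate | COC(=O)CCCCCCCCCCCCCCc1cc(OC)cc(OC)c1 | intermediate
7 | N-{[2,4-dimethoxy-6-(15-methoxy-15-oxopentadecyl)phenyl]methylidene}-N-methylmethanaminium chloride (aryl iminium chloride; formed in the flask, not isolated) | COC(=O)CCCCCCCCCCCCCCc1cc(OC)cc(OC)c1C=[N+](C)C.[Cl-] | intermediate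
8 | methyl 15-(2-formyl-3,5-dimethoxyphenyl)pentadecanoate | COC(=O)CCCCCCCCCCCCCCc1cc(OC)cc(OC)c1C=O | intermediate
9 | methyl 15-[2-(formyloxy)-3,5-dimethoxyphenyl]pentadecanoate (aryl formate; formed in the flask, not isolated) | COC(=O)CCCCCCCCCCCCCCc1cc(OC)cc(OC)c1OC=O | intermediate
10 | methyl 15-(2-hydroxy-3,5-dimethoxyphenyl)pentadecanoate | COC(=O)CCCCCCCCCCCCCCc1cc(OC)cc(OC)c1O | intermediate
11 | 15-(2-hydroxy-3,5-dimethoxyphenyl)pentadecanal | O=CCCCCCCCCCCCCCCc1cc(OC)cc(OC)c1O | intermediate
12 | 1-(triphenylphosphoranylidene)propan-2-one | CC(=O)C=P(c1ccccc1)(c1ccccc1)c1ccccc1 | starting material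
13 | (E)-18-(2-hydroxy-3,5-dimethoxyphenyl)octadec-3-en-2-one | CC(=O)/C=C/CCCCCCCCCCCCCCc1cc(OC)cc(OC)c1O | intermediate
14 | diethyl malonate | CCOC(=O)CC(=O)OCC | starting material
15 | diethyl 2-[18-(2-hydroxy-3,5-dimethoxyphenyl)-2-oxooctadecan-4-yl]propanedioate (Michael adduct, racemic; formed in the flask, not isolated) | CCOC(=O)C(C(=O)OCC)C(CC(C)=O)CCCCCCCCCCCCCCc1cc(OC)cc(OC)c1O | intermediate
16 | ethyl 2-[14-(2-hydroxy-3,5-dimethoxyphenyl)tetradecyl]-4,6-dioxocyclohexane-1-carboxylate (cyclic keto ester, racemic diastereomer mixture, present as its sodium enolate; not isolated) | CCOC(=O)C1C(=O)CC(=O)CC1CCCCCCCCCCCCCCc2cc(OC)cc(OC)c2O | intermediate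
17 | 2-[14-(2-hydroxy-3,5-dimethoxyphenyl)tetradecyl]-4,6-dioxocyclohexane-1-carboxylic acid (keto acid, racemic; not isolated) | OC(=O)C1C(=O)CC(=O)CC1CCCCCCCCCCCCCCc2cc(OC)cc(OC)c2O | intermediate
18 | 5-[14-(2-hydroxy-3,5-dimethoxyphenyl)tetradecyl]cyclohexane-1,3-dione (achiral) | O=C1CC(=O)CC(CCCCCCCCCCCCCCc2cc(OC)cc(OC)c2O)C1 | intermediate
19 | 3-chloro-5-[14-(2-hydroxy-3,5-dimethoxyphenyl)tetradecyl]cyclohex-2-en-1-one (racemic) | O=C1C=C(Cl)CC(CCCCCCCCCCCCCCc2cc(OC)cc(OC)c2O)C1 | intermediate
20 | macrocyclic 3-aryloxycyclohex-2-en-1-one (racemic): C-3 of the enone bonded to the ring B oxygen, C-5 joined through (CH2)14 to the ring B carbon ortho to that oxygen; ring B carries OMe ortho and para to the oxygen; 20-membered ring | COc1cc(OC)c2c(c1)CCCCCCCCCCCCCCC1CC(=O)C=C(C1)O2 | intermediate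
21 | macrocyclic diaryl ether: ring A a 3-aryloxy-5-alkylphenol, ring B a 2,4-dimethoxy-6-alkylphenoxy unit, the two alkyl positions joined by (CH2)14; di-O-methyl ether of the target | COc1cc(OC)c2c(c1)CCCCCCCCCCCCCCc1cc(O)cc(c1)O2 | intermediate
22 | CNP0173380.0: as 21 with OH in place of both OMe groups on ring B | Oc1cc2cc(c1)Oc1c(O)cc(O)cc1CCCCCCCCCCCCCC2 | target

**Count**

Total step count: 12. Longest linear sequence: 12 steps (1 to 22); 4, 12 and 14 enter as purchased reagents.

**Three steps most likely to fail**

Step 10. Ring closure may lose to intermolecular etherification, so that linear and cyclic oligomers build up, or the chloroenone may be consumed by base-induced self-condensation during the long addition. The fallback sets out from Grignard reagent 5, reuses 12 and 14, and returns at 20. It makes the ether bond intermolecularly and closes the large ring inside the chain by olefin metathesis.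
- Ring B piece: reagent 5 is coupled with 6-bromohex-1-ene under the conditions of step 3 to give 1-(hex-5-en-1-yl)-3,5-dimethoxybenzene F1. Vilsmeier formylation (POCl3, DMF, then water) passes through the aryl iminium chloride F2 to 2-(hex-5-en-1-yl)-4,6-dimethoxybenzaldehyde F3. Dakin oxidation with H2O2 and catalytic H2SO4 in MeOH (a peracid is avoided to spare the alkene) passes through 2-(hex-5-en-1-yl)-4,6-dimethoxyphenyl formate F4 to 2-(hex-5-en-1-yl)-4,6-dimethoxyphenol F5.
- Ring A piece: undec-10-enal and ylide 12 give (E)-tetradeca-3,13-dien-2-one F6. With diethyl malonate 14 under the conditions of step 8 this passes through the Michael adduct diethyl 2-(2-oxotetradec-13-en-4-yl)propanedioate F7, the keto ester ethyl 2-(dec-9-en-1-yl)-4,6-dioxocyclohexane-1-carboxylate F8 and the acid 2-(dec-9-en-1-yl)-4,6-dioxocyclohexane-1-carboxylic acid F9 to 5-(dec-9-en-1-yl)cyclohexane-1,3-dione F10. Oxalyl chloride with catalytic DMF converts it to 3-chloro-5-(dec-9-en-1-yl)cyclohex-2-en-1-one F11.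
- Joining and closure: phenol F5 and chloroenone F11 are joined with K2CO3 in DMF at ordinary concentration to 5-(dec-9-en-1-yl)-3-[2-(hex-5-en-1-yl)-4,6-dimethoxyphenoxy]cyclohex-2-en-1-one F12. Ring-closing metathesis with the second-generation Grubbs catalyst RuCl2(=CHPh)(PCy3)(H2IMes) in CH2Cl2 at 1 mM and 40 °C should close the 20-membered ring as the E/Z mixture of the macrocyclic alkene F13. Hydrogenation of its disubstituted C=C with H2 and RhCl(PPh3)3, which leaves the oxygen-substituted enone double bond, gives 20.

Step 11. Acid-promoted hydrolysis of the vinylogous aryl ester may reopen the macrocycle before dehydrogenation is complete, or the catalyst may precipitate as palladium metal. The fallback sets out from 20 and returns at 21, using stoichiometric α′-selenation and selenoxide elimination in place of catalysis. Kinetic deprotonation of 20 at C-6 with commercial LiN(iPr)2 in THF at −78 °C (the usual site for vinylogous esters), then PhSeCl, gives the 6-(phenylselanyl) derivative of 20 F14. H2O2 with pyridine in CH2Cl2 at 0 °C oxidises it to the selenoxide F15. Syn elimination toward the C-5 hydrogen gives the cross-conjugated dienone, which is the keto tautomer of 21 and should tautomerise to it. C-6 is epimerisable, so either diastereomer of the selenide can reach the syn arrangement.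

Step 9. Oxalyl chloride may also acylate the ring B phenol, so that reagent is used up and dione is left, or an aryl oxalate may survive the work-up. The fallback sets out from 18 and returns at 20; it masks the phenol as a silyl ether and lets fluoride trigger the ring closure. TBSCl and imidazole in DMF silylate both the enol and the phenol of 18 to the bis(silyl) compound F16. Its enol silyl ether, a vinylogous silyl ester, is hydrolysed on dilute-acid work-up to the aryl silyl ether dione F17. Oxalyl chloride with catalytic DMF then gives the silyl-protected chloroenone F18 with no free phenol present. Slow addition of F18 to CsF in DMF at 60 °C, at the dilution of step 10, removes the silyl group and releases the caesium phenoxide, which should cyclise in place to 20.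

**Further compounds**

F1 | step 10 | 1-(hex-5-en-1-yl)-3,5-dimethoxybenzene | C=CCCCCc1cc(OC)cc(OC)c1
F2 | step 10 | N-{[2-(hex-5-en-1-yl)-4,6-dimethoxyphenyl]methylidene}-N-methylmethanaminium chloride | C=CCCCCc1cc(OC)cc(OC)c1C=[N+](C)C.[Cl-]
F3 | step 10 | 2-(hex-5-en-1-yl)-4,6-dimethoxybenzaldehyde | C=CCCCCc1cc(OC)cc(OC)c1C=O
F4 | step 10 | 2-(hex-5-en-1-yl)-4,6-dimethoxyphenyl formate | C=CCCCCc1cc(OC)cc(OC)c1OC=O
F5 | step 10 | 2-(hex-5-en-1-yl)-4,6-dimethoxyphenol | C=CCCCCc1cc(OC)cc(OC)c1O
F6 | step 10 | (E)-tetradeca-3,13-dien-2-one | CC(=O)/C=C/CCCCCCCCC=C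
F7 | step 10 | diethyl 2-(2-oxotetradec-13-en-4-yl)propanedioate (racemic) | CCOC(=O)C(C(=O)OCC)C(CC(C)=O)CCCCCCCCC=C
F8 | step 10 | ethyl 2-(dec-9-en-1-yl)-4,6-dioxocyclohexane-1-carboxylate (racemic diastereomer mixture) | CCOC(=O)C1C(=O)CC(=O)CC1CCCCCCCCC=C
F9 | step 10 | 2-(dec-9-en-1-yl)-4,6-dioxocyclohexane-1-carboxylic acid (racemic) | OC(=O)C1C(=O)CC(=O)CC1CCCCCCCCC=C
F10 | step 10 | 5-(dec-9-en-1-yl)cyclohexane-1,3-dione | O=C1CC(=O)CC(CCCCCCCCC=C)C1
F11 | step 10 | 3-chloro-5-(dec-9-en-1-yl)cyclohex-2-en-1-one (racemic) | O=C1C=C(Cl)CC(CCCCCCCCC=C)C1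
F12 | step 10 | 5-(dec-9-en-1-yl)-3-[2-(hex-5-en-1-yl)-4,6-dimethoxyphenoxy]cyclohex-2-en-1-one (racemic) | C=CCCCCc1cc(OC)cc(OC)c1OC1=CC(=O)CC(CCCCCCCCC=C)C1
F13 | step 10 | macrocyclic alkene: 20 with a C=C between chain carbons 5 and 6 counted from ring B (E/Z mixture, racemic) | COc1cc(OC)c2c(c1)CCCCC=CCCCCCCCCC1CC(=O)C=C(C1)O2
F14 | step 11 | 6-(phenylselanyl) derivative of 20 (selenium on the CH between C=O and C-5; racemic diastereomer mixture) | COc1cc(OC)c2c(c1)CCCCCCCCCCCCCCC1C([Se]c3ccccc3)C(=O)C=C(C1)O2
F15 | step 11 | selenoxide of F14 | COc1cc(OC)c2c(c1)CCCCCCCCCCCCCCC1C([Se](=O)c3ccccc3)C(=O)C=C(C1)O2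
F16 | step 9 | 3-[(tert-butyldimethylsilyl)oxy]-5-{14-[2-(tert-butyldimethylsilyloxy)-3,5-dimethoxyphenyl]tetradecyl}cyclohex-2-en-1-one (racemic) | CC(C)(C)[Si](C)(C)OC1=CC(=O)CC(CCCCCCCCCCCCCCc2cc(OC)cc(OC)c2O[Si](C)(C)C(C)(C)C)C1
F17 | step 9 | 5-{14-[2-(tert-butyldimethylsilyloxy)-3,5-dimethoxyphenyl]tetradecyl}cyclohexane-1,3-dione | O=C1CC(=O)CC(CCCCCCCCCCCCCCc2cc(OC)cc(OC)c2O[Si](C)(C)C(C)(C)C)C1
F18 | step 9 | 3-chloro-5-{14-[2-(tert-butyldimethylsilyloxy)-3,5-dimethoxyphenyl]tetradecyl}cyclohex-2-en-1-one (racemic) | O=C1C=C(Cl)CC(CCCCCCCCCCCCCCc2cc(OC)cc(OC)c2O[Si](C)(C)C(C)(C)C)C1
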